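Assumption: the target has no stereocentre and no hindered axis, so it is achiral and the "single enantiomer" requirement does not apply. The CH(OMe) centre in 5, 8 and 9 is racemic and enolisable, and it is lost when the pyranone forms.

## Retrosynthetic overview
1. The C8–OH is installed last by para-selective C–H hydroxylation (Elbs) of the 5-hydroxyflavone, so ring A can come from symmetrical phloroglucinol.
2. The 7-OMe comes from chemoselective methylation of the 5,7-diol, because the 5-OH is chelated to C4=O.
3. Key step: C4–C4a and O1–C2 are cut together. This is a thermal [3+3] acylketene annulation (Mentzer) of unprotected phloroglucinol with an α-methoxy-β-keto ester that carries C2, C3(OMe), C4 and ring B. It needs no 2-hydroxyacetophenone, chalcone or Baker–Venkataraman step.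
4. The β-keto ester comes from C-acylation of the methyl methoxyacetate enolate with 2,3,4-trimethoxybenzoyl chloride.
5. Ring order: rings A and B are purchased, and ring C is the only ring formed (step 3).

## Route

Step 1
Reactants: 1 2,3,4-trimethoxybenzoic acid
Product: 2 2,3,4-trimethoxybenzoyl chloride
Conditions: (COCl)2 (1.3 equiv), DMF (cat.), CH2Cl2, 0 °C to rt, 2 h; evaporate, use crude
Reagents that add atoms: oxalyl chloride, ClC(=O)C(=O)Cl
Why: This is acid chloride formation through the catalytic Vilsmeier chloroiminium species, and the aryl methyl ethers are inert while all by-products are gases.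

Step 2
Reactants: 2 2,3,4-trimethoxybenzoyl chloride; 3 methyl methoxyacetate
Product: 5 methyl 2-methoxy-3-oxo-3-(2,3,4-trimethoxyphenyl)propanoate (racemic), via lithium enolate of methyl methoxyacetate 4 (not isolated)
Conditions: 3 (2.2 equiv), LDA (2.2 equiv, commercial solution), THF, −78 °C, 45 min; then 2 (1.0 equiv) in THF, −78 °C, 1 h; AcOH quench at −78 °C
Reagents that add atoms: none
Why: This is a crossed Claisen-type C-acylation of a preformed lithium ester enolate, in which the second equivalent of enolate deprotonates the more acidic product and so blocks double acylation and ketone addition; the new CH(OMe) centre is racemic and is erased in step 3.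

Step 3 (key step)
Reactants: 5 methyl 2-methoxy-3-oxo-3-(2,3,4-trimethoxyphenyl)propanoate; 6 phloroglucinol (anhydrous)
Product: 10 5,7-dihydroxy-3-methoxy-2-(2,3,4-trimethoxyphenyl)-4H-chromen-4-one, via acylketene 7 (not isolated), via aryl ester 8 (not isolated), via 1,3-diketone 9 (not isolated)
Conditions: 5 (1.0 equiv), 6 (1.5 equiv), neat melt, microwave, 240 °C, 10 min, open vessel under N2 sweep; triturate with water, recrystallise from MeOH
Reagents that add atoms: none
Why: This is the Mentzer pyrone synthesis, in which the enol of 5 loses MeOH thermally to give acylketene 7, a phenol OH of 6 traps it as ester 8, an uncatalysed thermal Fries shift gives the o-hydroxyaryl diketone 9, and cyclodehydration closes ring C; the symmetry of 6 allows only one regioisomer, the absence of acid suppresses the Pechmann coumarin pathway, and the α-methoxy ester is a substrate extension within a reaction type that accepts α-substituted β-keto esters.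

Step 4
Reactants: 10 5,7-dihydroxy-3-methoxy-2-(2,3,4-trimethoxyphenyl)-4H-chromen-4-one
Product: 11 5-hydroxy-3,7-dimethoxy-2-(2,3,4-trimethoxyphenyl)-4H-chromen-4-one
Conditions: MeI (1.05 equiv), K2CO3 (1.1 equiv), acetone, reflux, 3 h
Reagents that add atoms: iodomethane, CI
Why: This is a Williamson ether synthesis in which the 7-OH (a vinylogous acid) is the more acidic and more nucleophilic site, while the 5-OH is held in a hydrogen bond to C4=O and does not react with one equivalent of MeI.

Step 5
Reactants: 11 5-hydroxy-3,7-dimethoxy-2-(2,3,4-trimethoxyphenyl)-4H-chromen-4-one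
Product: 13 5,8-dihydroxy-3,7-dimethoxy-2-(2,3,4-trimethoxyphenyl)-4H-chromen-4-one (target), via potassium 8-sulfate 12 (not isolated)
Conditions: K2S2O8 (1.3 equiv), 10% aq KOH, pyridine, 15–20 °C, 24 h; acidify to pH 5 and extract unreacted 11 (recycled); aqueous phase with conc. HCl, Na2SO3, 90 °C, 30 min, N2
Reagents that add atoms: potassium peroxydisulfate, [K+].[K+].[O-]S(=O)(=O)OOS(=O)(=O)[O-]
Why: This is the Elbs persulfate oxidation, in which the only phenolate (O-5) attacks the peroxide oxygen through its free para carbon C8 to give the deactivated aryl sulfate 12, which cannot over-oxidise; brief hot dilute acid then cleaves its S–O bond, which is too mild for ether cleavage or Wessely–Moser isomerisation, and sulfite keeps the hydroquinone reduced.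

## Compound list
1 | 2,3,4-trimethoxybenzoic acid | OC(=O)c1ccc(OC)c(OC)c1OC | starting material
2 | 2,3,4-trimethoxybenzoyl chloride | ClC(=O)c1ccc(OC)c(OC)c1OC | intermediate
3 | methyl methoxyacetate | COCC(=O)OC | starting material
4 | lithium enolate of methyl methoxyacetate (geometry not defined, not isolated) | COC=C([O-])OC.[Li+] | intermediate
5 | methyl 2-methoxy-3-oxo-3-(2,3,4-trimethoxyphenyl)propanoate (racemic) | COC(=O)C(OC)C(=O)c1ccc(OC)c(OC)c1OC | intermediate
6 | phloroglucinol (benzene-1,3,5-triol) | Oc1cc(O)cc(O)c1 | starting material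
7 | 2-methoxy-3-oxo-3-(2,3,4-trimethoxyphenyl)prop-1-en-1-one (acylketene, not isolated) | COC(=C=O)C(=O)c1ccc(OC)c(OC)c1OC | intermediate
8 | 3,5-dihydroxyphenyl 2-methoxy-3-oxo-3-(2,3,4-trimethoxyphenyl)propanoate (racemic, not isolated) | COC(C(=O)Oc1cc(O)cc(O)c1)C(=O)c1ccc(OC)c(OC)c1OC | intermediate
9 | 2-methoxy-1-(2,3,4-trimethoxyphenyl)-3-(2,4,6-trihydroxyphenyl)propane-1,3-dione (racemic, not isolated) | COC(C(=O)c1c(O)cc(O)cc1O)C(=O)c1ccc(OC)c(OC)c1OC | intermediate
10 | 5,7-dihydroxy-3-methoxy-2-(2,3,4-trimethoxyphenyl)-4H-chromen-4-one | COc1ccc(-c2oc3cc(O)cc(O)c3c(=O)c2OC)c(OC)c1OC | intermediate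
11 | 5-hydroxy-3,7-dimethoxy-2-(2,3,4-trimethoxyphenyl)-4H-chromen-4-one | COc1ccc(-c2oc3cc(OC)cc(O)c3c(=O)c2OC)c(OC)c1OC | intermediate
12 | potassium 5-hydroxy-3,7-dimethoxy-4-oxo-2-(2,3,4-trimethoxyphenyl)-4H-chromen-8-yl sulfate (not isolated) | COc1ccc(-c2oc3c(OS(=O)(=O)[O-])c(OC)cc(O)c3c(=O)c2OC)c(OC)c1OC.[K+] | intermediate
13 | 5,8-dihydroxy-3,7,2',3',4'-pentamethoxyflavone (achiral) | COc1ccc(-c2oc3c(O)c(OC)cc(O)c3c(=O)c2OC)c(OC)c1OC | target

## Summary
Total step count: 5.
Longest linear sequence: 5 steps (1 → 2 → 5 → 10 → 11 → 13).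

## Steps most likely to fail and their fallbacks

**Step 3 (thermal annulation).**
- The risks are hydrolysis and decarboxylation of 5 by the water released, a second annulation on 10, and coumarin formation.
- The fallback is the classical acetophenone construction. It sets out from 6 (with 1 and 2) and returns to the route at 10.
- Houben–Hoesch reaction of 6 with methoxyacetonitrile (ZnCl2, HCl gas, Et2O, 0 °C) precipitates 2-methoxy-1-(2,4,6-trihydroxyphenyl)ethan-1-iminium chloride F3.
- Boiling F3 in water gives 2-methoxy-1-(2,4,6-trihydroxyphenyl)ethan-1-one F4.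
- Separately, 1 and 2 in pyridine give 2,3,4-trimethoxybenzoic anhydride F5.
- Allan–Robinson condensation of F4 with excess F5 and Et3N at 170 °C gives 5-hydroxy-3-methoxy-4-oxo-2-(2,3,4-trimethoxyphenyl)-4H-chromen-7-yl 2,3,4-trimethoxybenzoate F6.
- Saponification of F6 with KOH in aqueous EtOH, followed by acidification, gives 10.

**Step 5 (Elbs oxidation).**
- The risks are low conversion (typically 25–40% with recovered 11), poor solubility of the chelated phenol, and air oxidation of 13 to the 5,8-quinone.
- The fallback replaces direct C–H oxidation with formylation followed by an aryl migration. It sets out from 10 and returns at 13.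
- Duff formylation of 10 (hexamethylenetetramine, AcOH, 100 °C, then aq HCl) occurs ortho to the 7-OH. It gives 5,7-dihydroxy-3-methoxy-4-oxo-2-(2,3,4-trimethoxyphenyl)-4H-chromene-8-carbaldehyde F7, which is separated from any 6-formyl isomer.
- Selective 7-O-methylation (MeI, K2CO3, acetone) gives 5-hydroxy-3,7-dimethoxy-4-oxo-2-(2,3,4-trimethoxyphenyl)-4H-chromene-8-carbaldehyde F8.
- Dakin oxidation of F8 (H2O2, aq NaOH, pyridine, 0 °C to rt) is enabled by the para 5-phenolate. It passes through 5-hydroxy-3,7-dimethoxy-4-oxo-2-(2,3,4-trimethoxyphenyl)-4H-chromen-8-yl formate F9, which hydrolyses in the same flask to 13.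

**Step 2 (enolate acylation).**
- The risks are O-acylation, self-Claisen condensation of 3, and retro-Claisen cleavage on work-up.
- The fallback changes the bond formation from acylation to aldol addition plus oxidation. It sets out from enolate 4 (made from 3) and returns at 5.
- Commercial 2,3,4-trimethoxybenzaldehyde F1 is added to 4 at −78 °C. This gives methyl 3-hydroxy-2-methoxy-3-(2,3,4-trimethoxyphenyl)propanoate F2 as an inconsequential mixture of diastereomers.
- Dess–Martin periodinane in CH2Cl2 oxidises F2 to 5.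

## Further compounds
F1 | step 2 | 2,3,4-trimethoxybenzaldehyde (purchased) | O=Cc1ccc(OC)c(OC)c1OC
F2 | step 2 | methyl 3-hydroxy-2-methoxy-3-(2,3,4-trimethoxyphenyl)propanoate (racemic diastereomer mixture) | COC(=O)C(OC)C(O)c1ccc(OC)c(OC)c1OC
F3 | step 3 | 2-methoxy-1-(2,4,6-trihydroxyphenyl)ethan-1-iminium chloride | COCC(=[NH2+])c1c(O)cc(O)cc1O.[Cl-]
F4 | step 3 | 2-methoxy-1-(2,4,6-trihydroxyphenyl)ethan-1-one | COCC(=O)c1c(O)cc(O)cc1O
F5 | step 3 | 2,3,4-trimethoxybenzoic anhydride | COc1ccc(C(=O)OC(=O)c2ccc(OC)c(OC)c2OC)c(OC)c1OC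
F6 | step 3 | 5-hydroxy-3-methoxy-4-oxo-2-(2,3,4-trimethoxyphenyl)-4H-chromen-7-yl 2,3,4-trimethoxybenzoate | COc1ccc(-c2oc3cc(OC(=O)c4ccc(OC)c(OC)c4OC)cc(O)c3c(=O)c2OC)c(OC)c1OC
F7 | step 5 | 5,7-dihydroxy-3-methoxy-4-oxo-2-(2,3,4-trimethoxyphenyl)-4H-chromene-8-carbaldehyde | COc1ccc(-c2oc3c(C=O)c(O)cc(O)c3c(=O)c2OC)c(OC)c1OC
F8 | step 5 | 5-hydroxy-3,7-dimethoxy-4-oxo-2-(2,3,4-trimethoxyphenyl)-4H-chromene-8-carbaldehyde | COc1ccc(-c2oc3c(C=O)c(OC)cc(O)c3c(=O)c2OC)c(OC)c1OC
F9 | step 5 | 5-hydroxy-3,7-dimethoxy-4-oxo-2-(2,3,4-trimethoxyphenyl)-4H-chromen-8-yl formate | COc1ccc(-c2oc3c(OC=O)c(OC)cc(O)c3c(=O)c2OC)c(OC)c1OC
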